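**Plan**

- Retrosynthesis: after removal of three silyl ethers, the C2–C3 bond of ring C is cut (C–H insertion transform). C2 then reverts to the methyl of a methoxy group on C8a and C3 to a diazo-bearing carbon; further cuts are the diazo group, the C4–C4a bond (aryllithium plus Weinreb amide) and the two aryl–prenyl bonds.
- Feature used: C2 is an unsubstituted CH2 on O1, and C3 lies between the C4 carbonyl and ring B. O1–C2 can therefore be carried as an aryl methoxy group on ring A and C3 as an aryl/acyl carbene carbon that reaches those methoxy C–H bonds through a six-membered transition state.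
- Forward: ring B is built as an arylacetic Weinreb amide from 3-bromo-4,5-dihydroxybenzaldehyde (steps 1–7), and ring A as a prenylated bis-MOM anisole from 5-methoxyresorcinol (steps 8–9). They are joined at C4–C4a, MOM is exchanged for TIPS, the diazo group is introduced, and ring C is closed; only desilylation follows.
- Stereochemistry: the single stereocentre C3 (S) is created in the ring-closing C–H insertion under control of the chiral dirhodium carboxylate Rh2(PTTL)4 and meets neither base nor strong acid afterwards.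

Key step: step 14

Abbreviations: prenyl = 3-methylbut-2-en-1-yl; TIPS = triisopropylsilyl; MOM = methoxymethyl; ArB = 4-methoxy-3-prenyl-5-(TIPS-oxy)phenyl; PTTL = N-phthaloyl-tert-leucinate; p-ABSA = 4-acetamidobenzenesulfonyl azide; CDI = 1,1'-carbonyldiimidazole. Flavonoid numbering is used (O1, C2, C3, C4, C4a, C5–C8, C8a; ring B primed).

Assumption: Rh2(PTTL)4 is used as whichever enantiomer delivers the 3S configuration.

**Route**

Step 1
Reactants: 1 3-bromo-4,5-dihydroxybenzaldehyde
Product: 2 3-bromo-5-hydroxy-4-methoxybenzaldehyde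
Conditions: MeI (1.1 equiv), Li2CO3, DMF, 40 °C
Reagents that add atoms: iodomethane, CI
Why: The 4-hydroxyl, para to the formyl group and flanked by bromine, is the more acidic phenol, so the weak base Li2CO3 ionises only this one and Williamson O-methylation should occur there alone.

Step 2
Reactants: 2 3-bromo-5-hydroxy-4-methoxybenzaldehyde
Product: 3 3-bromo-4-methoxy-5-(TIPS-oxy)benzaldehyde
Conditions: TIPSCl, imidazole, DMF, rt
Reagents that add atoms: triisopropylsilyl chloride, CC(C)[Si](Cl)(C(C)C)C(C)C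
Why: Silyl ether formation at the remaining phenol with TIPSCl and imidazole gives a protecting group that withstands organolithiums, dilute acid and the later carbenoid and that fluoride removes at the end.

Step 3
Reactants: 3 3-bromo-4-methoxy-5-(TIPS-oxy)benzaldehyde
Product: 4 1-bromo-2-methoxy-5-(2-methoxyethenyl)-3-(TIPS-oxy)benzene (E/Z mixture)
Conditions: MeOCH2PPh3Cl, KOtBu, THF, 0 °C → rt
Reagents that add atoms: (methoxymethyl)triphenylphosphonium chloride, COC[P+](c1ccccc1)(c1ccccc1)c1ccccc1.[Cl-]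
Why: Wittig methoxymethylenation of the aryl aldehyde adds the one carbon that becomes C3 and leaves the carbonyl masked as an enol ether that is inert to the organolithium of the next step.

Step 4
Reactants: 4 1-bromo-2-methoxy-5-(2-methoxyethenyl)-3-(TIPS-oxy)benzene; 5 prenyl bromide
Product: 7 2-methoxy-5-(2-methoxyethenyl)-1-prenyl-3-(TIPS-oxy)benzene (E/Z mixture), via aryllithium 6 (not isolated)
Conditions: n-BuLi, THF, –78 °C; then CuI (10 mol%), 5, –78 °C → rt
Reagents that add atoms: none
Why: Bromine–lithium exchange at –78 °C outruns any reaction at the enol ether or silyl ether, and copper-catalysed allylic substitution of prenyl bromide by the aryllithium at its unhindered primary carbon should give the linear prenyl arene.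

Step 5
Reactants: 7 2-methoxy-5-(2-methoxyethenyl)-1-prenyl-3-(TIPS-oxy)benzene
Product: 8 2-[4-methoxy-3-prenyl-5-(TIPS-oxy)phenyl]acetaldehyde
Conditions: 2 M aq HCl, THF, 50 °C; product used without purification
Reagents that add atoms: water, O
Why: Acid-catalysed enol ether hydrolysis (protonation at the benzylic carbon, hydration of the oxocarbenium ion, loss of methanol) releases the arylacetaldehyde under conditions that an aryl TIPS ether and an isolated trisubstituted olefin tolerate.

Step 6
Reactants: 8 2-[4-methoxy-3-prenyl-5-(TIPS-oxy)phenyl]acetaldehyde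
Product: 9 2-[4-methoxy-3-prenyl-5-(TIPS-oxy)phenyl]acetic acid
Conditions: NaClO2, NaH2PO4, 2-methylbut-2-ene, t-BuOH/H2O, 0 °C → rt
Reagents that add atoms: sodium chlorite (NaClO2), [Na+].[O-]Cl=O
Why: Pinnick oxidation takes the aldehyde to the acid without touching the prenyl olefin or the electron-rich ring because 2-methylbut-2-ene traps the hypochlorous acid that is formed.

Step 7
Reactants: 9 2-[4-methoxy-3-prenyl-5-(TIPS-oxy)phenyl]acetic acid
Product: 11 N-methoxy-N-methyl-2-[4-methoxy-3-prenyl-5-(TIPS-oxy)phenyl]acetamide, via acyl imidazolide 10 (not isolated)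
Conditions: CDI, CH2Cl2, rt; then MeNHOMe·HCl, rt
Reagents that add atoms: N,O-dimethylhydroxylamine hydrochloride, CNOC.Cl
Why: Activation of the acid as its acyl imidazolide followed by aminolysis with N,O-dimethylhydroxylamine is a standard Weinreb amide formation that needs neither strong base nor acid.

Step 8
Reactants: 12 5-methoxyresorcinol (5-methoxybenzene-1,3-diol)
Product: 13 1-methoxy-3,5-bis(MOM-oxy)benzene
Conditions: MOMCl, i-Pr2NEt, CH2Cl2, 0 °C → rt
Reagents that add atoms: chloromethyl methyl ether, COCCl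
Why: Williamson-type alkylation of both phenols with MOMCl installs two acetal ethers that are stronger ortho-directing groups than the methoxy group already present.

Step 9
Reactants: 13 1-methoxy-3,5-bis(MOM-oxy)benzene; 5 prenyl bromide
Product: 15 5-methoxy-1,3-bis(MOM-oxy)-2-prenylbenzene, via aryllithium 14 (not isolated)
Conditions: n-BuLi, THF, 0 °C; then CuI (10 mol%), 5, –78 °C → rt
Reagents that add atoms: none
Why: Directed ortho-metalation should take place at the position flanked by both MOM ethers, where two coordinating acetal oxygens acidify the C–H bond most, and copper-catalysed allylic substitution of prenyl bromide at its primary carbon then gives the symmetric prenyl arene.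

Step 10
Reactants: 15 5-methoxy-1,3-bis(MOM-oxy)-2-prenylbenzene; 11 N-methoxy-N-methyl-2-[4-methoxy-3-prenyl-5-(TIPS-oxy)phenyl]acetamide
Product: 17 1-[2-methoxy-4,6-bis(MOM-oxy)-5-prenylphenyl]-2-[4-methoxy-3-prenyl-5-(TIPS-oxy)phenyl]ethanone, via aryllithium 16 (not isolated)
Conditions: n-BuLi, TMEDA, THF, –20 → 0 °C; then 11, –78 → 0 °C; H2O
Reagents that add atoms: none
Why: A second directed ortho-metalation can only reach the two equivalent ring positions between the methoxy group and a MOM ether, and the aryllithium adds to the Weinreb amide to give a chelated tetrahedral intermediate that collapses to the ketone only on work-up (Weinreb ketone synthesis), which forms the C4–C4a bond with the methoxy group at the future C8a.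

Step 11
Reactants: 17 1-[2-methoxy-4,6-bis(MOM-oxy)-5-prenylphenyl]-2-[4-methoxy-3-prenyl-5-(TIPS-oxy)phenyl]ethanone
Product: 18 1-[2,4-dihydroxy-6-methoxy-3-prenylphenyl]-2-[4-methoxy-3-prenyl-5-(TIPS-oxy)phenyl]ethanone
Conditions: 3 M aq HCl, MeOH, rt
Reagents that add atoms: none
Why: Acid-catalysed acetal cleavage in methanol removes both MOM ethers at room temperature, where an aryl TIPS ether is stable and an ortho-prenyl phenol should not yet cyclise to a chroman.

Step 12
Reactants: 18 1-[2,4-dihydroxy-6-methoxy-3-prenylphenyl]-2-[4-methoxy-3-prenyl-5-(TIPS-oxy)phenyl]ethanone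
Product: 19 1-[2-methoxy-5-prenyl-4,6-bis(TIPS-oxy)phenyl]-2-[4-methoxy-3-prenyl-5-(TIPS-oxy)phenyl]ethanone
Conditions: TIPSOTf (2.6 equiv), 2,6-lutidine, CH2Cl2, 0 °C → rt
Reagents that add atoms: triisopropylsilyl trifluoromethanesulfonate, CC(C)[Si](OS(=O)(=O)C(F)(F)F)(C(C)C)C(C)C
Why: Silyl ether formation with the highly electrophilic silyl triflate should cover both phenols, including the hydrogen-bonded one at the future C5, while 2,6-lutidine is too weak a base to convert the hindered ketone into a silyl enol ether.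

Step 13
Reactants: 19 1-[2-methoxy-5-prenyl-4,6-bis(TIPS-oxy)phenyl]-2-[4-methoxy-3-prenyl-5-(TIPS-oxy)phenyl]ethanone
Product: 20 2-diazo-1-[2-methoxy-5-prenyl-4,6-bis(TIPS-oxy)phenyl]-2-[4-methoxy-3-prenyl-5-(TIPS-oxy)phenyl]ethanone
Conditions: p-ABSA, DBU, MeCN, 0 °C → rt
Reagents that add atoms: 4-acetamidobenzenesulfonyl azide, CC(=O)Nc1ccc(cc1)S(=O)(=O)N=[N+]=[N-]
Why: The α-methylene group is both benzylic and next to the carbonyl, so DBU forms the enolate and Regitz diazo transfer from the sulfonyl azide should give the α-aryl-α-diazo ketone.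

Step 14
Reactants: 20 2-diazo-1-[2-methoxy-5-prenyl-4,6-bis(TIPS-oxy)phenyl]-2-[4-methoxy-3-prenyl-5-(TIPS-oxy)phenyl]ethanone
Product: 22 (3S)-3-[4-methoxy-3-prenyl-5-(TIPS-oxy)phenyl]-6-prenyl-5,7-bis(TIPS-oxy)chroman-4-one, via rhodium carbenoid 21 (not isolated)
Conditions: Rh2(PTTL)4 (2 mol%, the enantiomer that gives 3S being chosen by trial), CH2Cl2 (0.01 M), 20 added over 2 h, –20 °C → rt
Reagents that add atoms: none
Why: Proposed new method: loss of N2 from 20 at the divalent rhodium centres of Rh2(PTTL)4 should give the electrophilic aryl/acyl-substituted carbenoid 21, whose carbon C3 inserts through a concerted, asynchronous three-centre transition state into a C–H bond of the C8a methoxy group, a bond that the oxygen lone pair activates toward hydride-like transfer. The closest known reactions are the chiral dirhodium carboxylate-catalysed C–H insertions of 2-alkoxyaryl α-diazo ketones into O–CH2R groups that give chroman-4-ones and the enantioselective insertion of aryl-substituted carbenoids into methyl ether C–H bonds, whereas insertion of an α-aryl-α-keto carbenoid into an aryl methoxy group to close an isoflavanone has not been shown. Ring C closes as a six-membered ring (C3, C4, C4a, C8a, O1, C2) by a 1,6 C–H insertion that forms the C2–C3 bond. C3 becomes stereogenic at the moment of C–C bond formation, and its configuration is set by the chiral pocket of the four phthalimido-tert-leucinate ligands under neutral conditions that do not enolise the product. The step needs site selectivity and enantioselectivity: the C5 oxygen carries a bulky, poorly basic TIPS ether whose C–H bonds would demand a seven-membered or larger transition state and which pushes the rhodium-bearing carbon toward the methoxy side, both prenyl olefins are meta to the reacting positions and cannot reach the carbenoid, slow addition at high dilution suppresses intermolecular reactions, and an oxonium ylide at the methoxy oxygen should merely revert because a 1,2-methyl shift is slow.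

Step 15
Reactants: 22 (3S)-3-[4-methoxy-3-prenyl-5-(TIPS-oxy)phenyl]-6-prenyl-5,7-bis(TIPS-oxy)chroman-4-one
Product: 23 (3S)-5,7-dihydroxy-3-(3-hydroxy-4-methoxy-5-prenylphenyl)-6-prenylchroman-4-one (CNP0327275.1)
Conditions: HF·pyridine, pyridine, THF, 0 °C → rt
Reagents that add atoms: none
Why: Fluoride-mediated cleavage of the three aryl silyl ethers (formation of Si–F bonds) proceeds in a weakly acidic pyridine buffer that neither enolises C3 nor protonates the prenyl olefins, so the 3S configuration should be retained.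

**Compound list**

1 | 3-bromo-4,5-dihydroxybenzaldehyde | O=Cc1cc(O)c(O)c(Br)c1 | starting material
2 | 3-bromo-5-hydroxy-4-methoxybenzaldehyde | O=Cc1cc(O)c(OC)c(Br)c1 | intermediate
3 | 3-bromo-4-methoxy-5-(triisopropylsilyloxy)benzaldehyde | O=Cc1cc(O[Si](C(C)C)(C(C)C)C(C)C)c(OC)c(Br)c1 | intermediate
4 | 1-bromo-2-methoxy-5-(2-methoxyethenyl)-3-(triisopropylsilyloxy)benzene, E/Z mixture | COC=Cc1cc(O[Si](C(C)C)(C(C)C)C(C)C)c(OC)c(Br)c1 | intermediate
5 | prenyl bromide (1-bromo-3-methylbut-2-ene) | CC(C)=CCBr | starting material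
6 | [2-methoxy-5-(2-methoxyethenyl)-3-(triisopropylsilyloxy)phenyl]lithium | COC=Cc1cc(O[Si](C(C)C)(C(C)C)C(C)C)c(OC)c([Li])c1 | intermediate
7 | 2-methoxy-5-(2-methoxyethenyl)-1-(3-methylbut-2-en-1-yl)-3-(triisopropylsilyloxy)benzene, E/Z mixture | COC=Cc1cc(O[Si](C(C)C)(C(C)C)C(C)C)c(OC)c(CC=C(C)C)c1 | intermediate
8 | 2-[4-methoxy-3-(3-methylbut-2-en-1-yl)-5-(triisopropylsilyloxy)phenyl]acetaldehyde | O=CCc1cc(O[Si](C(C)C)(C(C)C)C(C)C)c(OC)c(CC=C(C)C)c1 | intermediate
9 | 2-[4-methoxy-3-(3-methylbut-2-en-1-yl)-5-(triisopropylsilyloxy)phenyl]acetic acid | OC(=O)Cc1cc(O[Si](C(C)C)(C(C)C)C(C)C)c(OC)c(CC=C(C)C)c1 | intermediate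
10 | 1-(imidazol-1-yl)-2-[4-methoxy-3-(3-methylbut-2-en-1-yl)-5-(triisopropylsilyloxy)phenyl]ethanone (acyl imidazolide) | O=C(Cc1cc(O[Si](C(C)C)(C(C)C)C(C)C)c(OC)c(CC=C(C)C)c1)n1ccnc1 | intermediate
11 | N-methoxy-N-methyl-2-[4-methoxy-3-(3-methylbut-2-en-1-yl)-5-(triisopropylsilyloxy)phenyl]acetamide | CON(C)C(=O)Cc1cc(O[Si](C(C)C)(C(C)C)C(C)C)c(OC)c(CC=C(C)C)c1 | intermediate
12 | 5-methoxyresorcinol (5-methoxybenzene-1,3-diol) | COc1cc(O)cc(O)c1 | starting material
13 | 1-methoxy-3,5-bis(methoxymethoxy)benzene | COCOc1cc(OC)cc(OCOC)c1 | intermediate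
14 | [4-methoxy-2,6-bis(methoxymethoxy)phenyl]lithium | COCOc1cc(OC)cc(OCOC)c1[Li] | intermediate
15 | 5-methoxy-1,3-bis(methoxymethoxy)-2-(3-methylbut-2-en-1-yl)benzene | COCOc1cc(OC)cc(OCOC)c1CC=C(C)C | intermediate
16 | [2-methoxy-4,6-bis(methoxymethoxy)-5-(3-methylbut-2-en-1-yl)phenyl]lithium | COCOc1cc(OC)c([Li])c(OCOC)c1CC=C(C)C | intermediate
17 | 1-[2-methoxy-4,6-bis(methoxymethoxy)-5-(3-methylbut-2-en-1-yl)phenyl]-2-[4-methoxy-3-(3-methylbut-2-en-1-yl)-5-(triisopropylsilyloxy)phenyl]ethanone | COCOc1cc(OC)c(C(=O)Cc2cc(O[Si](C(C)C)(C(C)C)C(C)C)c(OC)c(CC=C(C)C)c2)c(OCOC)c1CC=C(C)C | intermediate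
18 | 1-[2,4-dihydroxy-6-methoxy-3-(3-methylbut-2-en-1-yl)phenyl]-2-[4-methoxy-3-(3-methylbut-2-en-1-yl)-5-(triisopropylsilyloxy)phenyl]ethanone | COc1cc(O)c(CC=C(C)C)c(O)c1C(=O)Cc1cc(O[Si](C(C)C)(C(C)C)C(C)C)c(OC)c(CC=C(C)C)c1 | intermediate
19 | 1-[2-methoxy-5-(3-methylbut-2-en-1-yl)-4,6-bis(triisopropylsilyloxy)phenyl]-2-[4-methoxy-3-(3-methylbut-2-en-1-yl)-5-(triisopropylsilyloxy)phenyl]ethanone | COc1cc(O[Si](C(C)C)(C(C)C)C(C)C)c(CC=C(C)C)c(O[Si](C(C)C)(C(C)C)C(C)C)c1C(=O)Cc1cc(O[Si](C(C)C)(C(C)C)C(C)C)c(OC)c(CC=C(C)C)c1 | intermediate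
20 | 2-diazo-1-[2-methoxy-5-(3-methylbut-2-en-1-yl)-4,6-bis(triisopropylsilyloxy)phenyl]-2-[4-methoxy-3-(3-methylbut-2-en-1-yl)-5-(triisopropylsilyloxy)phenyl]ethanone | COc1cc(O[Si](C(C)C)(C(C)C)C(C)C)c(CC=C(C)C)c(O[Si](C(C)C)(C(C)C)C(C)C)c1C(=O)C(=[N+]=[N-])c1cc(O[Si](C(C)C)(C(C)C)C(C)C)c(OC)c(CC=C(C)C)c1 | intermediate
21 | rhodium carbenoid at C3 derived from 20 ([Rh] in the SMILES stands for the Rh2(PTTL)4 unit) | COc1cc(O[Si](C(C)C)(C(C)C)C(C)C)c(CC=C(C)C)c(O[Si](C(C)C)(C(C)C)C(C)C)c1C(=O)C(=[Rh])c1cc(O[Si](C(C)C)(C(C)C)C(C)C)c(OC)c(CC=C(C)C)c1 | intermediate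
22 | (3S)-3-[4-methoxy-3-(3-methylbut-2-en-1-yl)-5-(triisopropylsilyloxy)phenyl]-6-(3-methylbut-2-en-1-yl)-5,7-bis(triisopropylsilyloxy)chroman-4-one | COc1c(O[Si](C(C)C)(C(C)C)C(C)C)cc([C@H]2COc3cc(O[Si](C(C)C)(C(C)C)C(C)C)c(CC=C(C)C)c(O[Si](C(C)C)(C(C)C)C(C)C)c3C2=O)cc1CC=C(C)C | intermediate
23 | (3S)-5,7-dihydroxy-3-[3-hydroxy-4-methoxy-5-(3-methylbut-2-en-1-yl)phenyl]-6-(3-methylbut-2-en-1-yl)chroman-4-one (CNP0327275.1) | COc1c(O)cc([C@H]2COc3cc(O)c(CC=C(C)C)c(O)c3C2=O)cc1CC=C(C)C | target

**Step count and risks**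

Total step count: 15. Longest linear sequence: 13 steps (steps 1–7, then 10–15); steps 8–9 form the short ring A branch.

Steps most likely to fail:

1. Step 14. The carbenoid may be diverted before it inserts: attack of the methoxy oxygen with a subsequent methyl shift would give a benzofuranone, the carbenoid may dimerise, or insertion may occur with poor facial selectivity at C3. The fallback builds ring C by O1–C2 bond formation and sets C3 by dynamic kinetic resolution, all with known reactions. It sets out from 19. MgI2·OEt2 in toluene/ether cleaves, by chelation to the ketone, only the methyl ether next to the carbonyl and should give 1-[2-hydroxy-5-prenyl-4,6-bis(TIPS-oxy)phenyl]-2-[4-methoxy-3-prenyl-5-(TIPS-oxy)phenyl]ethanone F1. Heating with N,N-dimethylformamide dimethyl acetal supplies C2 and closes the isoflavone 3-[4-methoxy-3-prenyl-5-(TIPS-oxy)phenyl]-6-prenyl-5,7-bis(TIPS-oxy)-4H-chromen-4-one F2. Noyori-type asymmetric transfer hydrogenation with RuCl(p-cymene)[(S,S)-TsDPEN] and HCO2H/Et3N reduces the C2–C3 double bond and then, with dynamic kinetic resolution of the epimerising isoflavanone, the ketone, to give the cis alcohol (3S,4S)-3-[4-methoxy-3-prenyl-5-(TIPS-oxy)phenyl]-6-prenyl-5,7-bis(TIPS-oxy)chroman-4-ol F3. Oxidation with Dess–Martin periodinane buffered by NaHCO3 restores the ketone without touching C3, and the route is rejoined at 22.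

2. Step 10. Proton transfer from the acidic α-methylene of amide 11 to the hindered aryllithium may outrun carbonyl addition, which would return 15 and the amide. The fallback moves the electrophile to the aldehyde oxidation level and uses a non-basic organocerium nucleophile. It sets out from 15 and 8: 15 is lithiated as before to 16, transmetalated with anhydrous CeCl3 at –78 °C and added to aldehyde 8 to give the secondary alcohol 1-[2-methoxy-4,6-bis(MOM-oxy)-5-prenylphenyl]-2-[4-methoxy-3-prenyl-5-(TIPS-oxy)phenyl]ethanol F4, and Dess–Martin oxidation brings the route back at 17.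

3. Step 13. Enolate formation at the shielded, twisted ketone may be slow with DBU, and prolonged exposure to the amidine base may strip the silyl ethers ortho and para to the carbonyl, so that diazo transfer stalls. The fallback activates the α-position as a 1,3-dicarbonyl compound instead (detrifluoroacetylative diazo transfer). It sets out from 19: LiN(SiMe3)2 at –78 °C followed by 2,2,2-trifluoroethyl trifluoroacetate gives 4,4,4-trifluoro-1-[2-methoxy-5-prenyl-4,6-bis(TIPS-oxy)phenyl]-2-[4-methoxy-3-prenyl-5-(TIPS-oxy)phenyl]butane-1,3-dione F5, which with methanesulfonyl azide, Et3N and water in MeCN loses the trifluoroacetyl group and returns to the route at 20.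

**Further compounds**

F1 | step 14 | 1-[2-hydroxy-5-(3-methylbut-2-en-1-yl)-4,6-bis(triisopropylsilyloxy)phenyl]-2-[4-methoxy-3-(3-methylbut-2-en-1-yl)-5-(triisopropylsilyloxy)phenyl]ethanone | Oc1cc(O[Si](C(C)C)(C(C)C)C(C)C)c(CC=C(C)C)c(O[Si](C(C)C)(C(C)C)C(C)C)c1C(=O)Cc1cc(O[Si](C(C)C)(C(C)C)C(C)C)c(OC)c(CC=C(C)C)c1
F2 | step 14 | 3-[4-methoxy-3-(3-methylbut-2-en-1-yl)-5-(triisopropylsilyloxy)phenyl]-6-(3-methylbut-2-en-1-yl)-5,7-bis(triisopropylsilyloxy)-4H-chromen-4-one | COc1c(O[Si](C(C)C)(C(C)C)C(C)C)cc(-c2coc3cc(O[Si](C(C)C)(C(C)C)C(C)C)c(CC=C(C)C)c(O[Si](C(C)C)(C(C)C)C(C)C)c3c2=O)cc1CC=C(C)C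
F3 | step 14 | (3S,4S)-3-[4-methoxy-3-(3-methylbut-2-en-1-yl)-5-(triisopropylsilyloxy)phenyl]-6-(3-methylbut-2-en-1-yl)-5,7-bis(triisopropylsilyloxy)chroman-4-ol | COc1c(O[Si](C(C)C)(C(C)C)C(C)C)cc([C@H]2COc3cc(O[Si](C(C)C)(C(C)C)C(C)C)c(CC=C(C)C)c(O[Si](C(C)C)(C(C)C)C(C)C)c3[C@H]2O)cc1CC=C(C)C
F4 | step 10 | 1-[2-methoxy-4,6-bis(methoxymethoxy)-5-(3-methylbut-2-en-1-yl)phenyl]-2-[4-methoxy-3-(3-methylbut-2-en-1-yl)-5-(triisopropylsilyloxy)phenyl]ethanol (racemic) | COCOc1cc(OC)c(C(O)Cc2cc(O[Si](C(C)C)(C(C)C)C(C)C)c(OC)c(CC=C(C)C)c2)c(OCOC)c1CC=C(C)C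
F5 | step 13 | 4,4,4-trifluoro-1-[2-methoxy-5-(3-methylbut-2-en-1-yl)-4,6-bis(triisopropylsilyloxy)phenyl]-2-[4-methoxy-3-(3-methylbut-2-en-1-yl)-5-(triisopropylsilyloxy)phenyl]butane-1,3-dione | COc1cc(O[Si](C(C)C)(C(C)C)C(C)C)c(CC=C(C)C)c(O[Si](C(C)C)(C(C)C)C(C)C)c1C(=O)C(C(=O)C(F)(F)F)c1cc(O[Si](C(C)C)(C(C)C)C(C)C)c(OC)c(CC=C(C)C)c1
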